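The data are simulated with made-up constants; the scatter is artificial.

- 13.2 mM of X is the number to hold on to: this is the X ceiling, the concentration at which X stands still in this south-west flask, reckoned as its last X percentage times its Q charge.

| setting | south-west | flask |
|---|---|---|
| Q | 0.050 M | 0.050 M |
| G | 0.090 M | 0.0900 M |
| remark | the very flask that is asked about, followed so far |  |
| time |  | 25 min |

south-west run (percent of the Q charged)

| time / min | Q / % | X / % |
|---|---|---|
| 0.833 | 75.8 | 20.0 |
| 1.50 | 60.3 | 25.6 |
| 2.50 | 45.8 | 26.5 |
| 3.00 | 41.0 | 26.6 |
| 4.00 | 36.0 | 26.1 |
| 5.00 | 33.8 | 26.4 |

(each reading ± 0.5 percentage points)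

- at the start none of Q is in solution
- what has only dissolved of Q counts as not reacted
- a reading or a percentage of X counts all its forms, free or not
- the reaction counts as stopped when no species that holds the Q changes by six tenths of a point or more over the second half of the time

- at 25 min, what has stopped the reaction, if anything has (for what has run out or reacted, a solid counts together with what of it has only dissolved) (forward and back rates have come level / G has run out first / all of Q has reacted / it is still moving)
- part of the Q that has turned into other species by 25 min (what has only dissolved does not count)
- how much X there is at 25 min, in percent of the Q charged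

- In this flask, from 2.50 min to 5.00 min, X moves by 0.1 percentage points, inside the scatter of 0.5 points, while the Q reading falls 12 points, so I read that later fall as Q going into solution, which does not count as reacted, and I take G as the limiting reagent.
- When you come at 25 min, I reckon on X at 26.4% and on the same figure for conversion, and that conversion of mine is lower than the forecast's 68.2% (66.8% to 70%), by 42 points.
- The forecast says “a further product must be forming from X”, and it gives X at 26.4% (25.5% to 27%) and the end as G has run out first.
- Leave the Q charge alone, since my percentage is the ceiling divided by that charge.

    Q ⇌ J, rate k1*(cs1 - [J]) while solid is left; crystals form when [J] > cs1 (solubility = 21.0 mM, k = 0.0120 s⁻¹)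
    J + G → X (k = 7.30 L mol⁻¹ s⁻¹)
    Z ⇌ X, rate k3*(cs3 - [X]) while solid is left; crystals form when [X] > cs3 (solubility = 15.0 mM, k = 1.40 s⁻¹)
    G → E (k = 0.0390 s⁻¹)

- The flask ends with G has run out first, 0% of G left, conversion 26.5% and X 26.5%, which is 13.2 mM against the ceiling of 13.2 mM; at 25.0 min it holds Q at 31.5% and dissolved J at 42.0%. The neighbouring flask has 0.20 M of Q and the same G, so the ceiling over that charge gives 6.60%, and that flask stores X at 6.62% with 0% of its G left.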